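Before you spend L on this flask, decide whether 0.900 equiv of G is worth running at all, since the earlier runs let you reckon its outcome first.

| flask | L | G | remark | time |
|---|---|---|---|---|
| epsilon | 10 mM | 0.90 equiv | run made earlier |  |
| gamma | 15 mM | 0.90 equiv | run made earlier |  |
| delta | 20 mM | 1.8 equiv | run made earlier |  |
| flask | 20 mM | 0.900 equiv |  | 40 min |

| run | time / min | L / % | Z / % | D / % |
|---|---|---|---|---|
| epsilon | 3.00 | 8.6 | 75.6 | 13.3 |
| epsilon | 8.00 | 9.2 | 76.2 | 16.1 |
| epsilon | 15.0 | 11.8 | 75.7 | 12.8 |
| epsilon | 40.0 | 10.4 | 75.6 | 14.2 |
| gamma | 3.00 | 10.6 | 75.2 | 13.9 |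
| gamma | 8.00 | 9.0 | 74.5 | 13.6 |
| gamma | 15.0 | 11.1 | 74.3 | 13.1 |
| gamma | 40.0 | 9.2 | 77.2 | 14.3 |
| delta | 10.0 | 0.7 | 83.2 | 18.7 |
| delta | 20.0 | 0.7 | 83.5 | 16.2 |
| delta | 30.0 | 0 | 83.3 | 16.3 |
| delta | 40.0 | 0 | 84.3 | 15.6 |

(readings scatter by 1 percentage point)

1. why nothing more happens at 40 min, or that something still does (G has run out first / it is still moving / all of L has reacted)
2. conversion of L at 40 min
3. amount of Z at 40 min, in percent of the L charged
4. amount of D at 40 min, in percent of the L charged

- steps thought possible: L + G -> E; E -> Z; E -> D
- the reaction counts as stopped when no species that holds the L changes by six tenths of a point or more over the second half of the time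

My reckoning rests on the Z share, the Z formed per L consumed, taken as Z over Z plus D (a selectivity): summed over the epsilon, gamma and delta readings it is 0.841, a reading that I freeze, because it shows no trend with c(L) or with the G charge.

Two extreme flasks bracket this one. In the fast extreme, G is consumed as soon as it meets L, each L taking one G, so G is the limiting reagent, conversion equals the charge at 90.0%, and Z and D come to 75.6% and 14.4%. In the slow extreme, L is still falling at 40 min and Z stands short of that figure. At equal equivalents, a step between L and G should run faster in proportion to c(L), so the epsilon run, flat by its first reading at 3.00 min, leads me to expect this flask at that stage by about 1.50 min, far earlier than the asked time, which places it at the fast end.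

The forecast says G has run out first, with conversion 90%, Z 75.7% and D 14.3%, on the ground that “G runs out rather than the reaction being slow”; its Z and D stand beside my 75.6% and 14.4%.

The result for the flask is: G has run out first, with conversion 90.0%, Z 75.6% and D 14.4%.

    L + G → E (k = 33.0 M⁻¹ s⁻¹)
    E → Z (k = 0.680 s⁻¹)
    E → D (k = 0.130 s⁻¹)

At 4.00 min this flask already holds 0% of its G and 10.0% of its L, and at 400 min L still stands at 10.0%, the tenfold time leaving conversion unchanged. Carry the share to the neighbouring flask with 1.50 equiv of G, where the G charged exceeds the L charged, so that each L taking one G allows full conversion of L: the reckoning gives Z 84.1% and D 15.9%. That neighbour reaches conversion 100%, with Z 84.0% and D 16.0%, and 33% of its G remains.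

The numbers in the tables come from a simulation for an exercise, and the scatter is random.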